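**Retrosynthetic overview**

1. The strategy rests on ring B, the hexasubstituted benzene fused to the five-membered hydroxy-lactone (ring D). Its carbons are b1 (ether O to ring A), b2 (ester O of the seven-membered lactone, ring C), b3 (CH3), b4 (OH), b5 (lactone C=O) and b6 (lactol CH). The oxygens on b2 and b4 flank the methyl carbon b3, which is the pattern a vinylketene plus 1-siloxypropyne benzannulation leaves. Ring A carbons are a1 (OCH3), a2 (H), a3 (CH3), a4 (C=O), a5 (ether O) and a6 (OH).
2. Key disconnection: ring B is cut at b5–b6, b2–b3, b4–b5 and b1–b2 into diazo keto ester 16 and siloxyalkyne 19. Compound 16 already carries the a5–O–b1 ether as an enol ether and b6 as CH(OMe)2, so no aryl–O coupling between two crowded rings is needed.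
3. Compound 16 comes from ring A salicylate 8 (six steps from creosol) and enol tosylate 11 by vinylic substitution, saponification, two-carbon homologation and diazo transfer.
4. Ring order: A (bought), B (step 13), D (lactol lactone, step 14), C (carbodiimide lactonization, step 16).
5. The lactol carbon is fixed as a 1-phenylethyl acetal by crystallization-induced diastereomer transformation (step 18) and released with retention by hydrogenolysis (step 19).

Key step: step 13

Remark 1: the lactol carbon of ring D is a hemiacetal that can epimerize by ring–chain tautomerism. Its configuration is therefore fixed only on a covalent acetal in step 18, and the target is to be isolated cold from neutral aprotic solvent and kept as a solid.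

Remark 2: which acetal epimer crystallizes in step 18 cannot be predicted. The enantiomer of 1-phenylethanol that delivers the crystalline (R)-acetal is to be used in step 15.

Remark 3: the enol ether geometry of 12–16 is drawn E (the expected thermodynamic isomer). It has no consequence, because both isomers lead to the same arene.

**Route**

Step 1
Reactants: 1 2-methoxy-4-methylphenol (creosol)
Product: 2 2-hydroxy-3-methoxy-5-methylbenzaldehyde
Conditions: MgCl2, Et3N, (CH2O)n, MeCN, reflux; 1 M HCl work-up
Reagents that add atoms: paraformaldehyde (formaldehyde), C=O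
Why: Casnati–Skattebøl ortho-formylation through the magnesium phenoxide delivers formaldehyde only to the one free position ortho to the phenol.

Step 2
Reactants: 2 2-hydroxy-3-methoxy-5-methylbenzaldehyde
Product: 3 2-(benzyloxy)-3-methoxy-5-methylbenzaldehyde
Conditions: BnBr, K2CO3, DMF, rt
Reagents that add atoms: benzyl bromide, BrCc1ccccc1
Why: Williamson etherification of the salicylaldehyde phenol puts the hydrogenolysable group on the oxygen that ends as the a6 phenol.

Step 3
Reactants: 3 2-(benzyloxy)-3-methoxy-5-methylbenzaldehyde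
Product: 5 2-(benzyloxy)-3-methoxy-5-methylphenol, via aryl formate 4 (not isolated)
Conditions: mCPBA, CH2Cl2, 0 °C → rt; NaHCO3 wash; then K2CO3 (cat.), MeOH, rt
Reagents that add atoms: mCPBA, OOC(=O)c1cccc(Cl)c1
Why: Baeyer–Villiger (Dakin-type) oxidation of an ortho-alkoxybenzaldehyde proceeds by aryl migration to the formate, and mild methanolysis frees the phenol that will carry the diaryl ether.

Step 4
Reactants: 5 2-(benzyloxy)-3-methoxy-5-methylphenol
Product: 6 3-(benzyloxy)-2-hydroxy-4-methoxy-6-methylbenzaldehyde
Conditions: MgCl2, Et3N, (CH2O)n, MeCN, reflux; 1 M HCl work-up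
Reagents that add atoms: paraformaldehyde (formaldehyde), C=O
Why: a second Casnati–Skattebøl ortho-formylation, where only one ortho position is open and magnesium chelation excludes attack at the para position.

Step 5
Reactants: 6 3-(benzyloxy)-2-hydroxy-4-methoxy-6-methylbenzaldehyde
Product: 7 3-(benzyloxy)-2-hydroxy-4-methoxy-6-methylbenzoic acid
Conditions: NaClO2, NaH2PO4, 2-methyl-2-butene (large excess), t-BuOH/H2O, 0 °C → rt
Reagents that add atoms: sodium chlorite, [Na+].[O-]Cl=O
Why: Pinnick oxidation converts the aldehyde to the acid while the alkene scavenger removes the HOCl that could chlorinate the electron-rich ring.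

Step 6
Reactants: 7 3-(benzyloxy)-2-hydroxy-4-methoxy-6-methylbenzoic acid
Product: 8 tert-butyl 3-(benzyloxy)-2-hydroxy-4-methoxy-6-methylbenzoate
Conditions: Me2NCH(Ot-Bu)2, toluene, 80 °C
Reagents that add atoms: N,N-dimethylformamide di-tert-butyl acetal, CN(C)C(OC(C)(C)C)OC(C)(C)C
Why: esterification by O-alkylation of the carboxylate with the tert-butyl cation equivalent of the formamide acetal is insensitive to the two ortho substituents and leaves the hydrogen-bonded phenol free.

Step 7
Reactants: 9 methyl 3,3-dimethoxypropanoate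
Product: 11 methyl (Z)-2-(dimethoxymethyl)-3-(tosyloxy)acrylate, via sodium enolate 10 (not isolated)
Conditions: NaH, HCO2Me, THF, 0 °C → rt; evaporate volatiles; then TsCl, MeCN, 0 °C → rt
Reagents that add atoms: methyl formate, COC=O; p-toluenesulfonyl chloride, Cc1ccc(cc1)S(Cl)(=O)=O
Why: crossed Claisen formylation gives the chelated sodium enolate, and its O-sulfonylation gives a vinylogous mixed anhydride ready for addition–elimination.

Step 8
Reactants: 8 tert-butyl 3-(benzyloxy)-2-hydroxy-4-methoxy-6-methylbenzoate; 11 methyl (Z)-2-(dimethoxymethyl)-3-(tosyloxy)acrylate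
Product: 12 tert-butyl 3-(benzyloxy)-2-{[(E)-2-(dimethoxymethyl)-3-methoxy-3-oxoprop-1-enyl]oxy}-4-methoxy-6-methylbenzoate
Conditions: Cs2CO3, DMF, 0 °C → rt
Reagents that add atoms: none
Why: nucleophilic vinylic substitution (conjugate addition of the cesium phenoxide to the β-carbon, then loss of tosylate) forms the a5–O–b1 bond as a plain enol ether through an ester-stabilized carbanion that settles to the E product.

Step 9
Reactants: 12 tert-butyl 3-(benzyloxy)-2-{[(E)-2-(dimethoxymethyl)-3-methoxy-3-oxoprop-1-enyl]oxy}-4-methoxy-6-methylbenzoate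
Product: 13 (E)-3-[2-(benzyloxy)-6-(tert-butoxycarbonyl)-3-methoxy-5-methylphenoxy]-2-(dimethoxymethyl)acrylic acid
Conditions: LiOH·H2O, THF/H2O, rt; then 1 M HCl to pH 4, 0 °C
Reagents that add atoms: lithium hydroxide, [Li+].[OH-]
Why: saponification takes only the methyl ester, because the 2,6-disubstituted tert-butyl benzoate is inert to hydroxide and the push–pull β-aryloxyacrylate is a poor conjugate acceptor.

Step 10
Reactants: 13 (E)-3-[2-(benzyloxy)-6-(tert-butoxycarbonyl)-3-methoxy-5-methylphenoxy]-2-(dimethoxymethyl)acrylic acid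
Product: 15 tert-butyl 3-(benzyloxy)-2-{[(E)-5-tert-butoxy-2-(dimethoxymethyl)-3,5-dioxopent-1-enyl]oxy}-4-methoxy-6-methylbenzoate, via acyl imidazolide 14 (not isolated)
Conditions: CDI, THF, rt; then HO2CCH2CO2t-Bu, MgCl2, Et3N, MeCN, rt → 40 °C; aq. NH4Cl work-up
Reagents that add atoms: mono-tert-butyl malonate, OC(=O)CC(=O)OC(C)(C)C; 1,1'-carbonyldiimidazole (imidazolyl group in 14 only), O=C(n1ccnc1)n1ccnc1
Why: Masamune–Brooks homologation, in which the magnesium enolate of the malonic half ester C-acylates the acyl imidazolide and loses CO2 under near-neutral conditions that the acetal and enol ether tolerate.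

Step 11
Reactants: 15 tert-butyl 3-(benzyloxy)-2-{[(E)-5-tert-butoxy-2-(dimethoxymethyl)-3,5-dioxopent-1-enyl]oxy}-4-methoxy-6-methylbenzoate
Product: 16 tert-butyl 3-(benzyloxy)-2-{[(E)-5-tert-butoxy-4-diazo-2-(dimethoxymethyl)-3,5-dioxopent-1-enyl]oxy}-4-methoxy-6-methylbenzoate
Conditions: 4-AcNHC6H4SO2N3, Et3N, MeCN, 0 °C → rt
Reagents that add atoms: 4-acetamidobenzenesulfonyl azide, CC(=O)Nc1ccc(cc1)S(=O)(=O)N=[N+]=[N-]
Why: Regitz diazo transfer to the active methylene of a β-keto ester is fast and chemoselective.

Step 12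
Reactants: 17 1-propynyllithium
Product: 19 triisopropyl(prop-1-yn-1-yloxy)silane, via lithium ynolate 18 (not isolated)
Conditions: t-BuOOH (anhydrous), LiN(SiMe3)2, THF, −78 °C; add 17, −78 → 0 °C; then i-Pr3SiOTf, −78 °C → rt
Reagents that add atoms: tert-butyl hydroperoxide, CC(C)(C)OO; triisopropylsilyl triflate, CC(C)[Si](OS(=O)(=O)C(F)(F)F)(C(C)C)C(C)C
Why: electrophilic oxygen transfer from lithium tert-butyl peroxide to the acetylide gives the ynolate, which the hard silyl triflate traps on oxygen as an isolable bulky ynol ether.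

Step 13
Reactants: 16 tert-butyl 3-(benzyloxy)-2-{[(E)-5-tert-butoxy-4-diazo-2-(dimethoxymethyl)-3,5-dioxopent-1-enyl]oxy}-4-methoxy-6-methylbenzoate; 19 triisopropyl(prop-1-yn-1-yloxy)silane
Product: 24 tert-butyl 3-(benzyloxy)-2-[5-(tert-butoxycarbonyl)-6-(dimethoxymethyl)-2-hydroxy-3-methyl-4-(triisopropylsilyloxy)phenoxy]-4-methoxy-6-methylbenzoate, via vinylketene 20 (not isolated), via cyclobutenone 21 (not isolated), via dienylketene 22 (not isolated), via cyclohexadienone 23 (not isolated)
Conditions: 19 (3 equiv), hν (300 nm), degassed ClCH2CH2Cl, rt; then 80 °C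
Reagents that add atoms: none
Why: Proposed new method: light expels N2 from 16 and the aryloxyvinyl group shifts to the carbene carbon (Wolff rearrangement, forming b5–b6) to give the tert-butoxycarbonyl vinylketene 20; the nucleophilic methyl-bearing carbon of 19 attacks the ketene carbonyl carbon, the [2+2] adduct 21 (b2–b3 and b4–b5 formed) opens reversibly by four-electron electrocyclic opening to dienylketene 22, and 22 closes and tautomerizes through 23 to phenol 24. The closest known reaction type is the photochemical vinylketene–siloxyalkyne benzannulation of α,β-unsaturated α'-diazo ketones (Danheiser benzannulation), which has not been shown for a 2-diazo-1,3-keto ester, that is for an ester-substituted vinylketene, nor for a β-aryloxy group on the vinyl unit. Ring B is closed as a carbocycle by six-electron disrotatory electrocyclization between the ketene carbon b2 and the aryloxy-bearing terminus b1; no stereocenter is formed. The step needs migration of the vinyl group and not of the tert-butoxy group in the Wolff step, which the much higher migratory aptitude of an sp2 carbon over an alkoxy group in diazo keto esters should secure. It needs the regiochemistry in which the methyl carbon of the alkyne bonds to the ketene carbonyl, which the oxygen-polarized triple bond secures, and it needs cycloaddition across the ketene C=C instead of [4+2] capture through the ester carbonyl, which the bulk and low nucleophilicity of the tert-butyl ester oxygen are expected to disfavour. The excess of 19 should limit acylation of the product phenol by unreacted ketene, and the temperature is kept at 80 °C so that the tert-butyl esters do not fragment.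

Step 14
Reactants: 24 tert-butyl 3-(benzyloxy)-2-[5-(tert-butoxycarbonyl)-6-(dimethoxymethyl)-2-hydroxy-3-methyl-4-(triisopropylsilyloxy)phenoxy]-4-methoxy-6-methylbenzoate
Product: 25 3-(benzyloxy)-2-{[3,5-dihydroxy-6-methyl-1-oxo-7-(triisopropylsilyloxy)-1,3-dihydroisobenzofuran-4-yl]oxy}-4-methoxy-6-methylbenzoic acid (racemic at the lactol carbon)
Conditions: TFA/CH2Cl2/H2O (10:10:1), 0 °C → rt
Reagents that add atoms: water, O
Why: acidolysis removes both tert-butyl esters as isobutene and hydrolyses the dimethyl acetal, and the resulting ortho-formylbenzoic acid closes to the hydroxyphthalide (ring D) by ring–chain tautomerism, while the aryl silyl ether and the benzyl ether withstand brief TFA.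

Step 15
Reactants: 25 3-(benzyloxy)-2-{[3,5-dihydroxy-6-methyl-1-oxo-7-(triisopropylsilyloxy)-1,3-dihydroisobenzofuran-4-yl]oxy}-4-methoxy-6-methylbenzoic acid; 26 1-phenylethanol in the antipode that leads to the (R)-acetal in step 18
Product: 27 3-(benzyloxy)-2-{[5-hydroxy-6-methyl-1-oxo-3-(1-phenylethoxy)-7-(triisopropylsilyloxy)-1,3-dihydroisobenzofuran-4-yl]oxy}-4-methoxy-6-methylbenzoic acid (both epimers at the acetal carbon)
Conditions: 26 (3 equiv), CSA (cat.), 4 Å MS, CH2Cl2, rt
Reagents that add atoms: none
Why: acid-catalysed pseudo-ester (lactol acetal) formation caps the lactol before the ring A acid is activated; no facial control is expected here, the hindered ring A acid is not esterified under Fischer conditions, and the mild acid at rt should not ionize the benzylic alcohol.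

Step 16
Reactants: 27 3-(benzyloxy)-2-{[5-hydroxy-6-methyl-1-oxo-3-(1-phenylethoxy)-7-(triisopropylsilyloxy)-1,3-dihydroisobenzofuran-4-yl]oxy}-4-methoxy-6-methylbenzoic acid
Product: 28 depsidone with ring C closed that carries the a6 benzyl ether plus the b4 triisopropylsilyl ether plus the 1-phenylethyl acetal at the ring D carbon (both acetal epimers)
Conditions: DCC, DMAP (cat.), CH2Cl2 (2 mM), rt
Reagents that add atoms: none
Why: Steglich-type carbodiimide lactonization closes the seven-membered ring because the only free phenol (b2) and the only acid (on a4) are held next to each other across the diaryl ether, and high dilution suppresses oligomers.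

Step 17
Reactants: 28 silylated depsidone acetal (both acetal epimers)
Product: 29 depsidone with free b4 phenol that carries the a6 benzyl ether plus the 1-phenylethyl acetal (both acetal epimers)
Conditions: Bu4NF, AcOH, THF, 0 °C
Reagents that add atoms: none
Why: fluoride cleaves the aryl silyl ether, and the acetic acid buffer keeps the phenoxide from opening the aryl ester of ring C and leaves the acetal untouched.

Step 18
Reactants: 29 depsidone acetal (both acetal epimers)
Product: 30 depsidone acetal as the single diastereomer with (R) configuration at the ring D acetal carbon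
Conditions: CSA (cat.), toluene/heptane, 50 °C → 5 °C, slow cooling, seeding
Reagents that add atoms: none
Why: crystallization-induced diastereomer transformation, in which the pseudo-ester carbon epimerizes in solution by reversible acid-catalysed opening of the lactone to the alkoxy-oxocarbenium ion while the less soluble diastereomer crystallizes, so the 1-phenylethyl group and the lattice together set the configuration of the future lactol carbon.

Step 19
Reactants: 30 depsidone acetal (single diastereomer)
Product: 31 target depsidone with free a6 and b4 phenols and the (R)-configured lactol in ring D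
Conditions: H2 (1 atm), Pd/C, EtOAc, rt; filter, concentrate cold, crystallize
Reagents that add atoms: none
Why: hydrogenolysis cleaves the two benzylic C–O bonds remote from the stereocenter (the aryl benzyl ether and the O–CH(CH3)Ph bond of the acetal), so the lactol is released with retention under neutral conditions, the unhindered phenyl rings binding the catalyst more readily than the hexasubstituted ring B.

**Compound list**

1 | 2-methoxy-4-methylphenol (creosol) | COc1cc(C)ccc1O | starting material
2 | 2-hydroxy-3-methoxy-5-methylbenzaldehyde | COc1cc(C)cc(C=O)c1O | intermediate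
3 | 2-(benzyloxy)-3-methoxy-5-methylbenzaldehyde | COc1cc(C)cc(C=O)c1OCc1ccccc1 | intermediate
4 | 2-(benzyloxy)-3-methoxy-5-methylphenyl formate | COc1cc(C)cc(OC=O)c1OCc1ccccc1 | intermediate
5 | 2-(benzyloxy)-3-methoxy-5-methylphenol | COc1cc(C)cc(O)c1OCc1ccccc1 | intermediate
6 | 3-(benzyloxy)-2-hydroxy-4-methoxy-6-methylbenzaldehyde | COc1cc(C)c(C=O)c(O)c1OCc1ccccc1 | intermediate
7 | 3-(benzyloxy)-2-hydroxy-4-methoxy-6-methylbenzoic acid | COc1cc(C)c(C(=O)O)c(O)c1OCc1ccccc1 | intermediate
8 | tert-butyl 3-(benzyloxy)-2-hydroxy-4-methoxy-6-methylbenzoate | COc1cc(C)c(C(=O)OC(C)(C)C)c(O)c1OCc1ccccc1 | intermediate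
9 | methyl 3,3-dimethoxypropanoate | COC(=O)CC(OC)OC | starting material
10 | sodium (Z)-2-(dimethoxymethyl)-3-methoxy-3-oxoprop-1-en-1-olate | [Na+].[O-]/C=C(\C(=O)OC)C(OC)OC | intermediate
11 | methyl (Z)-2-(dimethoxymethyl)-3-(tosyloxy)acrylate | COC(=O)/C(=C\OS(=O)(=O)c1ccc(C)cc1)C(OC)OC | intermediate
12 | tert-butyl 3-(benzyloxy)-2-{[(E)-2-(dimethoxymethyl)-3-methoxy-3-oxoprop-1-enyl]oxy}-4-methoxy-6-methylbenzoate | COc1cc(C)c(C(=O)OC(C)(C)C)c(O/C=C(/C(=O)OC)C(OC)OC)c1OCc1ccccc1 | intermediate
13 | (E)-3-[2-(benzyloxy)-6-(tert-butoxycarbonyl)-3-methoxy-5-methylphenoxy]-2-(dimethoxymethyl)acrylic acid | COc1cc(C)c(C(=O)OC(C)(C)C)c(O/C=C(/C(=O)O)C(OC)OC)c1OCc1ccccc1 | intermediate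
14 | acyl imidazolide of 13 | COc1cc(C)c(C(=O)OC(C)(C)C)c(O/C=C(/C(=O)n2ccnc2)C(OC)OC)c1OCc1ccccc1 | intermediate
15 | tert-butyl 3-(benzyloxy)-2-{[(E)-5-tert-butoxy-2-(dimethoxymethyl)-3,5-dioxopent-1-enyl]oxy}-4-methoxy-6-methylbenzoate | COc1cc(C)c(C(=O)OC(C)(C)C)c(O/C=C(/C(=O)CC(=O)OC(C)(C)C)C(OC)OC)c1OCc1ccccc1 | intermediate
16 | tert-butyl 3-(benzyloxy)-2-{[(E)-5-tert-butoxy-4-diazo-2-(dimethoxymethyl)-3,5-dioxopent-1-enyl]oxy}-4-methoxy-6-methylbenzoate | COc1cc(C)c(C(=O)OC(C)(C)C)c(O/C=C(/C(=O)C(=[N+]=[N-])C(=O)OC(C)(C)C)C(OC)OC)c1OCc1ccccc1 | intermediate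
17 | 1-propynyllithium | [Li]C#CC | starting material
18 | lithium prop-1-yn-1-olate | [Li+].[O-]C#CC | intermediate
19 | triisopropyl(prop-1-yn-1-yloxy)silane | CC#CO[Si](C(C)C)(C(C)C)C(C)C | intermediate
20 | tert-butoxycarbonyl (aryloxyvinyl)ketene from 16 | COc1cc(C)c(C(=O)OC(C)(C)C)c(O/C=C(/C(=C=O)C(=O)OC(C)(C)C)C(OC)OC)c1OCc1ccccc1 | intermediate
21 | 4-(aryloxyvinyl)-4-(tert-butoxycarbonyl)-2-methyl-3-(triisopropylsilyloxy)cyclobut-2-enone (racemic) | COc1cc(C)c(C(=O)OC(C)(C)C)c(O/C=C(/C2(C(=O)OC(C)(C)C)C(=O)C(C)=C2O[Si](C(C)C)(C(C)C)C(C)C)C(OC)OC)c1OCc1ccccc1 | intermediate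
22 | dienylketene from ring opening of 21 | COc1cc(C)c(C(=O)OC(C)(C)C)c(O/C=C(/C(C(=O)OC(C)(C)C)=C(/O[Si](C(C)C)(C(C)C)C(C)C)C(C)=C=O)C(OC)OC)c1OCc1ccccc1 | intermediate
23 | 6-aryloxycyclohexa-2,4-dienone tautomer of 24 (racemic) | COc1cc(C)c(C(=O)OC(C)(C)C)c(OC2C(=O)C(C)=C(O[Si](C(C)C)(C(C)C)C(C)C)C(C(=O)OC(C)(C)C)=C2C(OC)OC)c1OCc1ccccc1 | intermediate
24 | tert-butyl 3-(benzyloxy)-2-[5-(tert-butoxycarbonyl)-6-(dimethoxymethyl)-2-hydroxy-3-methyl-4-(triisopropylsilyloxy)phenoxy]-4-methoxy-6-methylbenzoate | COc1cc(C)c(C(=O)OC(C)(C)C)c(Oc2c(O)c(C)c(O[Si](C(C)C)(C(C)C)C(C)C)c(C(=O)OC(C)(C)C)c2C(OC)OC)c1OCc1ccccc1 | intermediate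
25 | 3-(benzyloxy)-2-{[3,5-dihydroxy-6-methyl-1-oxo-7-(triisopropylsilyloxy)-1,3-dihydroisobenzofuran-4-yl]oxy}-4-methoxy-6-methylbenzoic acid (racemic lactol) | COc1cc(C)c(C(=O)O)c(Oc2c(O)c(C)c(O[Si](C(C)C)(C(C)C)C(C)C)c3C(=O)OC(O)c23)c1OCc1ccccc1 | intermediate
26 | 1-phenylethanol (one antipode; 1-phenylethyl stereochemistry not shown here or in 27–30, F7 and F8) | CC(O)c1ccccc1 | starting material
27 | 1-phenylethyl acetal of 25 (both epimers at the acetal carbon) | COc1cc(C)c(C(=O)O)c(Oc2c(O)c(C)c(O[Si](C(C)C)(C(C)C)C(C)C)c3C(=O)OC(OC(C)c4ccccc4)c23)c1OCc1ccccc1 | intermediate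
28 | depsidone, a6 benzyl ether, b4 triisopropylsilyl ether, 1-phenylethyl acetal (both acetal epimers) | COc1cc(C)c2c(c1OCc1ccccc1)Oc1c(c(C)c(O[Si](C(C)C)(C(C)C)C(C)C)c3c1C(OC(C)c1ccccc1)OC3=O)OC2=O | intermediate
29 | depsidone, a6 benzyl ether, free b4 phenol, 1-phenylethyl acetal (both acetal epimers) | COc1cc(C)c2c(c1OCc1ccccc1)Oc1c(c(C)c(O)c3c1C(OC(C)c1ccccc1)OC3=O)OC2=O | intermediate
30 | depsidone acetal, single diastereomer, (R) at the acetal carbon | COc1cc(C)c2c(c1OCc1ccccc1)Oc1c(c(C)c(O)c3c1[C@H](OC(C)c1ccccc1)OC3=O)OC2=O | intermediate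
31 | target depsidone, (R)-lactol | COc1cc(C)c2c(c1O)Oc1c(c(C)c(O)c3c1[C@H](O)OC3=O)OC2=O | target

**Totals and risks**

Total step count: 19. Longest linear sequence: 17 steps (steps 1–6, 8–11, 13–19, from creosol).

Steps most likely to fail:

1. Step 13 (proposed new method). The ester-substituted ketene may be captured by the ynol ether through its ester carbonyl in a [4+2] mode, giving a pyranone instead of the cyclobutenone. The product phenol may also be acylated by unreacted ketene, or the tert-butyl ester may fragment on heating. The fallback uses the established substrate class, a diazo ketone with no acceptor on the diazo carbon, and sets out from acid 13.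
   - The mixed anhydride (i-BuOCOCl, N-methylmorpholine, THF, −15 °C) is treated with diazomethane to give the parent diazo ketone F1. The push–pull, trisubstituted enol ether is a poor dipolarophile, so acylation of diazomethane should win over cycloaddition.
   - Irradiation of F1 with 19 under the conditions of step 13 should give the ring B phenol that lacks the b5 carboxyl carbon, F2.
   - Bu4NF/AcOH frees the b4 phenol to give resorcinol F3.
   - Casnati–Skattebøl formylation (MgCl2, Et3N, paraformaldehyde) can attack only b5, the one free position of ring B and ortho to the new phenol, giving aldehyde F4.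
   - Pinnick oxidation gives acid F5.
   - TFA/CH2Cl2/H2O as in step 14 gives lactol acid F6, and acetalization with 26 as in step 15 gives acetal acid F7.
   - Carbodiimide lactonization as in step 16 returns to the route at compound 29, the desilylation of step 17 being already done.

2. Step 18. Neither acetal epimer may crystallize, the mixture may oil out, or the acid may strip the auxiliary faster than it epimerizes the acetal. The fallback sets out from 29 and replaces crystallization by physical separation. Preparative chromatography on silica separates the two diastereomers into 30 and the (S)-acetal epimer F8. F8 is re-equilibrated to the epimer mixture 29 with catalytic CSA in CH2Cl2 and separated again, so the material is funnelled to 30, where the route is rejoined.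

3. Step 19. The lactol may be over-reduced through its aldehyde tautomer to the phthalide, the exocyclic C–O bond at the acetal carbon may be hydrogenolysed in place of the O–CH(CH3)Ph bond, or the lactol may racemize in solution during a slow cleavage. The fallback sets out from 29 (the epimer mixture suffices) and avoids hydrogen.
   - Aqueous TFA in CH2Cl2 hydrolyses the pseudo-ester to the racemic O-benzyl lactol depsidone F9.
   - BCl3 with pentamethylbenzene in CH2Cl2 at −78 °C cleaves the aryl benzyl ether to the racemic lactol F10.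
   - F10 is converted into 31 by crystallization under racemizing conditions (attrition-enhanced deracemization of a slurry seeded with (R) crystals taken from a small chiral-chromatography sample). This requires conglomerate behaviour; otherwise a cocrystal with an enantiopure neutral coformer is to be screened.

**Further compounds**

F1 | step 13 | tert-butyl 3-(benzyloxy)-2-{[(E)-4-diazo-2-(dimethoxymethyl)-3-oxobut-1-enyl]oxy}-4-methoxy-6-methylbenzoate | COc1cc(C)c(C(=O)OC(C)(C)C)c(O/C=C(/C(=O)C=[N+]=[N-])C(OC)OC)c1OCc1ccccc1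
F2 | step 13 | tert-butyl 3-(benzyloxy)-2-[6-(dimethoxymethyl)-2-hydroxy-3-methyl-4-(triisopropylsilyloxy)phenoxy]-4-methoxy-6-methylbenzoate | COc1cc(C)c(C(=O)OC(C)(C)C)c(Oc2c(O)c(C)c(O[Si](C(C)C)(C(C)C)C(C)C)cc2C(OC)OC)c1OCc1ccccc1
F3 | step 13 | tert-butyl 3-(benzyloxy)-2-[6-(dimethoxymethyl)-2,4-dihydroxy-3-methylphenoxy]-4-methoxy-6-methylbenzoate | COc1cc(C)c(C(=O)OC(C)(C)C)c(Oc2c(O)c(C)c(O)cc2C(OC)OC)c1OCc1ccccc1
F4 | step 13 | tert-butyl 3-(benzyloxy)-2-[6-(dimethoxymethyl)-5-formyl-2,4-dihydroxy-3-methylphenoxy]-4-methoxy-6-methylbenzoate | COc1cc(C)c(C(=O)OC(C)(C)C)c(Oc2c(O)c(C)c(O)c(C=O)c2C(OC)OC)c1OCc1ccccc1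
F5 | step 13 | 3-[2-(benzyloxy)-6-(tert-butoxycarbonyl)-3-methoxy-5-methylphenoxy]-2-(dimethoxymethyl)-4,6-dihydroxy-5-methylbenzoic acid | COc1cc(C)c(C(=O)OC(C)(C)C)c(Oc2c(O)c(C)c(O)c(C(=O)O)c2C(OC)OC)c1OCc1ccccc1
F6 | step 13 | 3-(benzyloxy)-2-[(3,5,7-trihydroxy-6-methyl-1-oxo-1,3-dihydroisobenzofuran-4-yl)oxy]-4-methoxy-6-methylbenzoic acid (racemic lactol) | COc1cc(C)c(C(=O)O)c(Oc2c(O)c(C)c(O)c3C(=O)OC(O)c23)c1OCc1ccccc1
F7 | step 13 | 1-phenylethyl acetal of F6 (both epimers at the acetal carbon) | COc1cc(C)c(C(=O)O)c(Oc2c(O)c(C)c(O)c3C(=O)OC(OC(C)c4ccccc4)c23)c1OCc1ccccc1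
F8 | step 18 | depsidone acetal, (S) at the acetal carbon | COc1cc(C)c2c(c1OCc1ccccc1)Oc1c(c(C)c(O)c3c1[C@@H](OC(C)c1ccccc1)OC3=O)OC2=O
F9 | step 19 | racemic O-benzyl lactol depsidone | COc1cc(C)c2c(c1OCc1ccccc1)Oc1c(c(C)c(O)c3c1C(O)OC3=O)OC2=O
F10 | step 19 | racemic lactol depsidone (racemate of 31) | COc1cc(C)c2c(c1O)Oc1c(c(C)c(O)c3c1C(O)OC3=O)OC2=O
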